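**Plan**

- Retrosynthesis: the amide bond N-1–C-2 of the 17-membered ring is not cut as a macrolactam. It is traced back by three N-to-N acyl shifts, through the C-2–N-14 amide (13-membered ring) and the C-2–N-9 amide (8-membered ring), to the C-2–N-5 bond of an N-alkylated (R)-4-nonylazetidin-2-one.
- Enabling feature: N-5, C-4 (nonyl), C-3 and C-2(=O) of the macrocycle are a 3-aminoacyl unit, the open form of an azetidin-2-one. N-9, N-14 and N-1 follow N-5 at three, four and three carbons, so every shift passes a six-, seven- or six-membered tetrahedral intermediate.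
- Further cuts: N-5–C-6 (lactam N-alkylation), C-17–N-1 (azide), the two N–C bonds that join the outer propyl arms to a putrescine bis-carbamate, and the bond between the first and second carbon of the nonyl chain (copper-mediated coupling).
- Forward order: the azetidinone is closed on L-aspartate, the nonyl chain and then the linear polyamine chain are attached, and the ring grows 4 to 8 to 13 to 17 in the last step without a macrolactamization.
- Stereochemistry: C-4 is the alpha-carbon of L-aspartic acid and is never touched; the label changes from S to R only because the former carboxyl carbon becomes a chain CH2.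

Key step: step 11

Remark: atom labels (N-1, C-2, C-3, C-4, N-5, N-9, N-14) follow the ring numbering of the target and are kept for the same atoms in every intermediate; dibenzyl L-aspartate is taken as its commercial p-toluenesulfonate salt.

**Route**

Step 1
Reactants: 1 dibenzyl L-aspartate p-toluenesulfonate
Product: 4 benzyl (S)-4-oxoazetidine-2-carboxylate, via N-silyl diester 2 (not isolated), via N-silyl lactam 3 (not isolated)
Conditions: Et3N (2.2 equiv), Me3SiCl (1.1 equiv), Et2O, 0 °C, filter; t-BuMgCl (1.1 equiv), Et2O, 0 °C to rt; 2 M HCl/NH4Cl (aq)
Reagents that add atoms: none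
Why: The hindered Grignard base deprotonates the N-silylamine and the magnesium amide closes onto the beta-ester (intramolecular ester aminolysis, 4-exo-trig lactamization), the silyl group preventing intermolecular acylation and being lost in the acidic work-up; the alpha-carbon takes no part, so the S configuration of the amino acid is carried over.

Step 2
Reactants: 4 benzyl (S)-4-oxoazetidine-2-carboxylate
Product: 5 (S)-4-(hydroxymethyl)azetidin-2-one
Conditions: NaBH4, MeOH, 0 °C to rt
Reagents that add atoms: none
Why: The ester, activated by the adjacent lactam nitrogen, should be reduced to the primary alcohol while the less electrophilic lactam carbonyl stays intact (chemoselective borohydride reduction of an ester), and at 0 °C reduction should outpace enolization at the stereocentre.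

Step 3
Reactants: 5 (S)-4-(hydroxymethyl)azetidin-2-one
Product: 7 (S)-4-(iodomethyl)azetidin-2-one, via mesylate 6 (not isolated)
Conditions: MsCl, Et3N, CH2Cl2, 0 °C; evaporate; NaI, acetone, reflux
Reagents that add atoms: sodium iodide, [Na+].[I-]
Why: Mesylation of the primary alcohol and Finkelstein substitution by iodide in acetone (SN2 at a primary carbon) exchange OH for I; the lactam N–H is too weakly nucleophilic to be sulfonylated and the neighbouring stereocentre is not involved.

Step 4
Reactants: 7 (S)-4-(iodomethyl)azetidin-2-one
Product: 8 (S)-1-(tert-butyldimethylsilyl)-4-(iodomethyl)azetidin-2-one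
Conditions: t-BuMe2SiCl, Et3N, DMF, 0 °C to rt
Reagents that add atoms: tert-butyldimethylsilyl chloride, CC(C)(C)[Si](C)(C)Cl
Why: N-Silylation of the lactam with the silyl chloride and amine base masks the acidic N–H, which would otherwise quench the organometallic reagent of step 5, and the bulky silyl group also shields the lactam carbonyl.

Step 5
Reactants: 8 (S)-1-(tert-butyldimethylsilyl)-4-(iodomethyl)azetidin-2-one; 9 1-bromooctane
Product: 12 (R)-1-(tert-butyldimethylsilyl)-4-nonylazetidin-2-one, via octylmagnesium bromide 10 (not isolated), via magnesium dioctylcuprate 11 (not isolated)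
Conditions: 9 (3 equiv), Mg, THF, rt; CuBr·SMe2 (1.5 equiv), THF, −40 °C; 8, −40 to 0 °C; aq NH4Cl
Reagents that add atoms: none
Why: Copper-mediated sp3–sp3 coupling of a primary alkyl iodide with a dialkylcuprate (substitution at the CH2–I carbon) should be faster at low temperature than attack on the hindered N-silyl lactam carbonyl; C-4 is next to, not at, the reacting carbon, so its geometry is kept and only the descriptor turns from S to R because the side chain now ranks below the ring CH2.

Step 6
Reactants: 12 (R)-1-(tert-butyldimethylsilyl)-4-nonylazetidin-2-one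
Product: 13 (R)-4-nonylazetidin-2-one
Conditions: Bu4NF, AcOH, THF, 0 °C
Reagents that add atoms: none
Why: Fluoride cleaves the labile N–Si bond of the silyl lactam (desilylation), and the acetic acid buffer protonates the lactam anion at once so that it cannot open a second lactam.

Step 7
Reactants: 14 butane-1,4-diamine
Product: 15 dibenzyl butane-1,4-diylbiscarbamate
Conditions: CbzCl (2.2 equiv), NaOH (aq), CH2Cl2, 0 °C to rt
Reagents that add atoms: benzyl chloroformate, O=C(Cl)OCc1ccccc1
Why: Schotten–Baumann acylation of both primary amines with the chloroformate gives the bis-carbamate, which leaves one N–H per nitrogen for a single alkylation and is later removed by the same hydrogenolysis that reduces the azide.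

Step 8
Reactants: 15 dibenzyl butane-1,4-diylbiscarbamate; 16 1-bromo-3-chloropropane
Product: 17 dibenzyl butane-1,4-diylbis[(3-chloropropyl)carbamate]
Conditions: NaH (2.4 equiv), DMF, 0 °C; added to 16 (8 equiv), DMF, 0 °C to rt
Reagents that add atoms: 1-bromo-3-chloropropane (second molecule of 16), ClCCCBr
Why: Twofold N-alkylation of the disodium bis-carbamate (SN2), in which each of the two carbamate nitrogens takes up one molecule of the dihalide at the carbon bearing bromide, the better leaving group, so that two 3-chloropropyl arms are attached; adding the dianion to a large excess of the dihalide should suppress bridging of two carbamates by one propane unit.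

Step 9
Reactants: 13 (R)-4-nonylazetidin-2-one; 17 dibenzyl butane-1,4-diylbis[(3-chloropropyl)carbamate]
Product: 18 benzyl (3-chloropropyl)[4-((benzyloxycarbonyl){3-[(R)-2-nonyl-4-oxoazetidin-1-yl]propyl}amino)butyl]carbamate
Conditions: NaH (1.1 equiv), DMF, 0 °C; 17 (3 equiv), Bu4NI (0.1 equiv), rt to 40 °C
Reagents that add atoms: none
Why: N-Alkylation of the lactam sodium salt (SN2, helped by in-situ Finkelstein exchange with catalytic iodide) by one end of the symmetric dichloride, whose threefold excess should hold the reaction at mono-substitution and is recovered; the tertiary carbamates have no acidic hydrogen and C-4 is not touched.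

Step 10
Reactants: 18 benzyl (3-chloropropyl)[4-((benzyloxycarbonyl){3-[(R)-2-nonyl-4-oxoazetidin-1-yl]propyl}amino)butyl]carbamate
Product: 19 benzyl (3-azidopropyl)[4-((benzyloxycarbonyl){3-[(R)-2-nonyl-4-oxoazetidin-1-yl]propyl}amino)butyl]carbamate
Conditions: NaN3 (3 equiv), DMF, 65 °C
Reagents that add atoms: sodium azide, [Na+].[N-]=[N+]=[N-]
Why: SN2 displacement of the primary chloride (and of any iodide left from the halide exchange in step 9) by azide brings in N-1 in a form that cannot attack the lactam and is unmasked together with the carbamates.

Step 11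
Reactants: 19 benzyl (3-azidopropyl)[4-((benzyloxycarbonyl){3-[(R)-2-nonyl-4-oxoazetidin-1-yl]propyl}amino)butyl]carbamate
Product: 23 (R)-4-nonyl-1,5,9,14-tetraazacycloheptadecan-2-one, via triamine lactam 20 (not isolated), via eight-membered lactam 21 (not isolated), via thirteen-membered lactam 22 (not isolated)
Conditions: H2 (1 atm), 10% Pd/C, EtOH, rt; filter; 50 °C; evaporate (toluene azeotrope); KH, H2N(CH2)3NH2, rt, about 0.02 M; aq NH4Cl
Reagents that add atoms: none
Why: Proposed new method: hydrogenolysis frees N-9, N-14 and N-1 together, and N-9 should add to the strained lactam carbonyl C-2 in a 6-exo-trig sense; collapse of the six-membered tetrahedral intermediate with cleavage of C-2–N-5 turns the four-membered ring into the eight-membered lactam 21, which is the known transamidative ring expansion of N-(3-aminopropyl)azetidin-2-ones. In the amide base, N-14 should then add to the same carbonyl (7-exo-trig) and expel N-9 to give the thirteen-membered lactam 22, and N-1 should add (6-exo-trig) and expel N-14 to give the seventeen-membered ring of 23; both shifts are zip ring enlargements of N-(aminoalkyl) lactams, the closest known reaction type. New is the linking of the strain-release shift to two zip shifts, one of them across a four-carbon spacer, with nothing isolated in between. No stereocentre is formed, and C-4 keeps its configuration because no bond to it changes and it is not alpha to the carbonyl. The selectivity required is acyl transfer that stays intramolecular and runs forward only: ring strain pays for the first shift, the three- and four-carbon spacers make every addition a six- or seven-membered closure so that no large-ring transition state arises, and the final secondary amide alone carries an N–H acidic enough to be fully deprotonated, which takes 23 out of the equilibria. The base is introduced only when the azetidinone has already rearranged, so the solvent amine cannot open it, and room temperature at about 0.02 M should hold back oligomerisation and beta-elimination of N-5.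

**Compound list**

1 | dibenzyl L-aspartate p-toluenesulfonate | N[C@@H](CC(=O)OCc1ccccc1)C(=O)OCc1ccccc1.Cc1ccc(cc1)S(=O)(=O)O | starting material
2 | dibenzyl N-(trimethylsilyl)-L-aspartate | C[Si](C)(C)N[C@@H](CC(=O)OCc1ccccc1)C(=O)OCc1ccccc1 | intermediate (not isolated)
3 | benzyl (S)-4-oxo-1-(trimethylsilyl)azetidine-2-carboxylate | O=C(OCc1ccccc1)[C@@H]1CC(=O)N1[Si](C)(C)C | intermediate (not isolated)
4 | benzyl (S)-4-oxoazetidine-2-carboxylate | O=C(OCc1ccccc1)[C@@H]1CC(=O)N1 | intermediate
5 | (S)-4-(hydroxymethyl)azetidin-2-one | OC[C@@H]1CC(=O)N1 | intermediate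
6 | [(S)-4-oxoazetidin-2-yl]methyl methanesulfonate | CS(=O)(=O)OC[C@@H]1CC(=O)N1 | intermediate (not isolated)
7 | (S)-4-(iodomethyl)azetidin-2-one | IC[C@@H]1CC(=O)N1 | intermediate
8 | (S)-1-(tert-butyldimethylsilyl)-4-(iodomethyl)azetidin-2-one | IC[C@@H]1CC(=O)N1[Si](C)(C)C(C)(C)C | intermediate
9 | 1-bromooctane | CCCCCCCCBr | starting material
10 | octylmagnesium bromide | CCCCCCCC[Mg]Br | intermediate (not isolated)
11 | magnesium dioctylcuprate, (C8H17)2CuMgBr | CCCCCCCC[Cu-]CCCCCCCC.[Mg+]Br | intermediate (not isolated)
12 | (R)-1-(tert-butyldimethylsilyl)-4-nonylazetidin-2-one | CCCCCCCCC[C@@H]1CC(=O)N1[Si](C)(C)C(C)(C)C | intermediate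
13 | (R)-4-nonylazetidin-2-one | CCCCCCCCC[C@@H]1CC(=O)N1 | intermediate
14 | butane-1,4-diamine | NCCCCN | starting material
15 | dibenzyl butane-1,4-diylbiscarbamate | O=C(NCCCCNC(=O)OCc1ccccc1)OCc1ccccc1 | intermediate
16 | 1-bromo-3-chloropropane | ClCCCBr | starting material
17 | dibenzyl butane-1,4-diylbis[(3-chloropropyl)carbamate] | ClCCCN(CCCCN(CCCCl)C(=O)OCc1ccccc1)C(=O)OCc1ccccc1 | intermediate
18 | benzyl (3-chloropropyl)[4-((benzyloxycarbonyl){3-[(R)-2-nonyl-4-oxoazetidin-1-yl]propyl}amino)butyl]carbamate | CCCCCCCCC[C@@H]1CC(=O)N1CCCN(CCCCN(CCCCl)C(=O)OCc1ccccc1)C(=O)OCc1ccccc1 | intermediate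
19 | benzyl (3-azidopropyl)[4-((benzyloxycarbonyl){3-[(R)-2-nonyl-4-oxoazetidin-1-yl]propyl}amino)butyl]carbamate | CCCCCCCCC[C@@H]1CC(=O)N1CCCN(CCCCN(CCCN=[N+]=[N-])C(=O)OCc1ccccc1)C(=O)OCc1ccccc1 | intermediate
20 | (R)-1-[3-({4-[(3-aminopropyl)amino]butyl}amino)propyl]-4-nonylazetidin-2-one | CCCCCCCCC[C@@H]1CC(=O)N1CCCNCCCCNCCCN | intermediate (not isolated)
21 | (R)-1-{4-[(3-aminopropyl)amino]butyl}-4-nonyl-1,5-diazocan-2-one | CCCCCCCCC[C@@H]1CC(=O)N(CCCCNCCCN)CCCN1 | intermediate (not isolated)
22 | (R)-1-(3-aminopropyl)-4-nonyl-1,5,9-triazacyclotridecan-2-one | CCCCCCCCC[C@@H]1CC(=O)N(CCCN)CCCCNCCCN1 | intermediate (not isolated)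
23 | (R)-4-nonyl-1,5,9,14-tetraazacycloheptadecan-2-one | CCCCCCCCC[C@@H]1CC(=O)NCCCNCCCCNCCCN1 | target

**Count**

Total steps: 11. Longest linear sequence: 9 steps (steps 1 to 6, then 9, 10 and 11, from 1 to 23). The linchpin 17 is made in a 2-step side branch (steps 7 and 8).

**Steps most likely to fail**

Step 11. The relay may stall before N-1 is reached. The four-carbon hop from N-9 to N-14 has to pass a seven-membered tetrahedral intermediate and may be slow enough for intermolecular aminolysis by the solvent amide, oligomerisation or base-induced beta-elimination of N-5 to take over. The fallback uses known chemistry, sets out from 19 and returns at 23. Acid methanolysis of the azetidinone (HCl in MeOH, 40 °C) opens the C-2–N-5 bond and should give the ring-opened azido bis-carbamate methyl ester F1. Hydrogenolysis (H2, Pd/C, MeOH, then K2CO3) frees the three remaining nitrogens and gives the tetraamino methyl ester F2. An antimony-templated macrolactamization (Sb(OEt)3, benzene, reflux), in which the four nitrogens gather on the metal and the ester is delivered to the terminal primary amine, then closes N-1–C-2 to give 23.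

Step 5. The organometallic reagent may attack the lactam carbonyl or the silicon, or iodine–metal exchange followed by beta-elimination may open the ring instead of substitution. The fallback sets out from 8 and returns at 12. SN2 alkylation of lithium oct-1-ynide (oct-1-yne, n-BuLi, THF/DMPU, −30 to 0 °C) by the iodide should give (R)-1-(tert-butyldimethylsilyl)-4-(non-2-yn-1-yl)azetidin-2-one F3. Hydrogenation of the triple bond (H2, Pd/C, EtOAc) completes the nonyl chain and gives 12.

Step 9. Substitution at the chloride may be slow enough for the lactam anion to condense with itself, and both ends of the linchpin may react. The fallback builds the chain outward from the lactam, sets out from 13 and returns at 18. Alkylation of 13 at the bromide end of 16 (powdered KOH, Bu4NBr, THF) should give (R)-1-(3-chloropropyl)-4-nonylazetidin-2-one F4. The monosodium salt of 15 (in excess; NaH, NaI, DMF, 50 °C) is alkylated by F4 to give the mono-alkylated bis-carbamate F5. Its remaining carbamate N–H is then alkylated with 16 (NaH, DMF, 0 °C to rt) to give 18.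

**Further compounds**

F1 | step 11 | methyl (R)-3-{[3-({4-[(3-azidopropyl)(benzyloxycarbonyl)amino]butyl}(benzyloxycarbonyl)amino)propyl]amino}dodecanoate | CCCCCCCCC[C@@H](NCCCN(CCCCN(CCCN=[N+]=[N-])C(=O)OCc1ccccc1)C(=O)OCc1ccccc1)CC(=O)OC
F2 | step 11 | methyl (R)-3-{[3-({4-[(3-aminopropyl)amino]butyl}amino)propyl]amino}dodecanoate | CCCCCCCCC[C@@H](NCCCNCCCCNCCCN)CC(=O)OC
F3 | step 5 | (R)-1-(tert-butyldimethylsilyl)-4-(non-2-yn-1-yl)azetidin-2-one | CCCCCCC#CC[C@@H]1CC(=O)N1[Si](C)(C)C(C)(C)C
F4 | step 9 | (R)-1-(3-chloropropyl)-4-nonylazetidin-2-one | CCCCCCCCC[C@@H]1CC(=O)N1CCCCl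
F5 | step 9 | benzyl {4-[(benzyloxycarbonyl)amino]butyl}{3-[(R)-2-nonyl-4-oxoazetidin-1-yl]propyl}carbamate | CCCCCCCCC[C@@H]1CC(=O)N1CCCN(CCCCNC(=O)OCc1ccccc1)C(=O)OCc1ccccc1
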